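The runs were computed for substances that don't exist; scatter was added.

Start with a subtraction: take product from the charge and call the rest the pool. Then climb the ladder.

the same everywhere: substrate 0.063 M
- Saturday's: acid 6.3 mM; scavenger 0.063 M; the very flask that is asked about, followed so far
- Thursday's: acid 13 mM; scavenger 0.063 M; run made earlier
- flask: acid 6.30 mM; scavenger 0.0630 M; time 12 h

| run | time / h | substrate / % | product / % |
|---|---|---|---|
| Saturday's | 0.200 | 80.0 | 1.8 |
| Saturday's | 0.333 | 70.4 | 3.2 |
| Saturday's | 0.667 | 53.0 | 5.1 |
| Saturday's | 1.33 | 37.6 | 8.2 |
| Saturday's | 2.50 | 27.7 | 12.2 |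
| Thursday's | 1.50 | 30.7 | 14.7 |
| Thursday's | 3.00 | 23.7 | 22.2 |
| Thursday's | 5.00 | 21.0 | 31.4 |
| Thursday's | 6.00 | 18.5 | 34.0 |
| Thursday's | 8.00 | 17.2 | 41.3 |

(readings scatter by 0.5 percentage points)

* part of the substrate that has reacted at 12 h
* pH of the solution at 12 h

- acid is the free proton; pH is minus the decimal logarithm of its molar concentration
- what has gone from substrate into another species counts as reacted, even if it can come back

Fastest rung: by 0.667 h, Saturday's flask has lost substrate down to 53.0%, yet product stands at 5.1%. So substrate fills an unseen reservoir. Slower rung: Saturday's flask gives a drain constant of 0.0381 h⁻¹ from its last two readings, a rough reading. Its time, 26.3 h, is far longer than that first fall.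

So treat the reservoir as a pre-equilibrium and carry one number. Thursday's last reading gives 0.293: this is the free share, substrate as a fraction of the pool. Saturday's last reading gives 0.315 at half of Thursday's acid.

Thursday's flask made twice its acid charge as product and still climbed. So take acid as returned each turn, and pH as that of the charge.

Run Saturday's drain on to 12 h: the pool is 61.1% of the charge. Reacted is one minus share times pool, 82.1%.

The forecast says 80.3%, between 77.5% and 83%, lower than this reckoning. It gives pH 2.2, between 2.15 and 2.3, holding that “Acid therefore acts as a catalyst and isn't consumed”.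

The flask gives 80.3% and pH 2.20.

    substrate + acid → weak acid + acid + product (k = 13.0 M⁻¹ h⁻¹)
    weak acid ⇌ conjugate base + acid, settled at all times (K = 7.90 × 10⁻⁶ M)
    substrate → weak acid + product (k = 0.0250 h⁻¹)
    substrate + weak acid ⇌ idle adduct, settled at all times (K = 50.0 M⁻¹)
    weak acid + scavenger → scavenged by-product (k = 120 M⁻¹ h⁻¹)
    substrate ⇌ dormant form (K = 2.10, k = 1.00 h⁻¹)

In the flask at 12.0 h, nearly all of the reservoir is the dormant form, the resting state of substrate: it holds 44.3% beside 0.266% of idle adduct, more than the 19.7% of substrate. Put the flask's product, 35.7%, through the share: reacted comes to 81.2%. Now take the neighbour with 0.025 M of acid. Its product is 73.0%, so the same share gives 92.1%. That neighbour flask gives 92.6%.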